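**Plan**

1. Locants: each half is a decahydro-1-benzoxepine (O1, C2 gem-dimethyl, C3–O, quaternary C5a, linker carbon C6, C7, ring-fusion C9a); the left (methylidene) half carries primes.
2. Enabling feature: in both carbocycles C7 (C=CH2 or C(Me)OAc) sits between the linker-bearing C6 and the quaternary C5a. This is the pattern left when the quaternary carbon of a 1-alkynylcyclopentanol shifts from the carbinol carbon to the alkyne, so each six-membered carbocycle is cut at C5a–C6 back to a five-membered ketone.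
3. Cuts, in retrosynthetic order: acetates and C7′=CH2; C5a′–C6′ (second ring expansion) and C7′–alkyne (acetylide union); C7–CH3; linker CH2–CH2 (conjugate alkynylation of the right enone); C5a–C6 (first ring expansion); O1–C2 (7-endo epoxide opening); side chain of 2-methylcyclopentane-1,3-dione.
4. Forward: dione → enzymatic desymmetrisation → epoxide → oxepane-fused cyclopentanone 7 (serves both halves) → right carbocycle by ring expansion → propargyl arm and methyl carbinol → acetylide adds to a second molecule of 7 → left carbocycle by ring expansion → hydrogenation, methylenation, acetylation, desilylation.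
5. Stereochemistry: C5a and C9a from the ketoreductase, C3 from the Shi epoxidation; C6 and C6′ are set α to a ketone (equatorial, thermodynamic; hydrogenation anti to the angular methyl); C7 by equatorial attack of the methyl nucleophile opposite the axial angular methyl.

Key step: step 7

Remark: the five-membered precursors are numbered as cyclopenta[b]oxepines (C5a quaternary, C6 carbonyl or carbinol, C8a ring-fusion CH–O).
Remark: a ketoreductase giving the (2R,3S) alcohol (hydroxyl cis to methyl) is assumed to be available from a commercial enzyme panel.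

**Route**

Step 1
Reactants: 1 2-methylcyclopentane-1,3-dione; 2 acrolein
Product: 3 3-(1-methyl-2,5-dioxocyclopentyl)propanal
Conditions: H2O, rt
Reagents that add atoms: none
Why: Michael addition of the acidic cyclic 1,3-dione to acrolein in water is a standard way to build the quaternary carbon with a three-carbon aldehyde arm; no stereocentre is formed.

Step 2
Reactants: 3 3-(1-methyl-2,5-dioxocyclopentyl)propanal
Product: 4 2-methyl-2-(4-methylpent-3-en-1-yl)cyclopentane-1,3-dione
Conditions: i-PrPPh3I, n-BuLi, THF, −78 → 0 °C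
Reagents that add atoms: isopropyltriphenylphosphonium iodide, CC(C)[P+](c1ccccc1)(c1ccccc1)c1ccccc1.[I-]
Why: Wittig olefination with the non-stabilised isopropylidene ylide should engage the aldehyde far faster than the two hindered ring ketones and completes the trisubstituted olefin of the side chain.

Step 3
Reactants: 4 2-methyl-2-(4-methylpent-3-en-1-yl)cyclopentane-1,3-dione
Product: 5 (2R,3S)-3-hydroxy-2-methyl-2-(4-methylpent-3-en-1-yl)cyclopentan-1-one (hydroxyl cis to methyl)
Conditions: ketoreductase (NADPH-dependent), NADP+ (cat.), i-PrOH, phosphate buffer pH 7, 30 °C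
Reagents that add atoms: none
Why: Enzymatic desymmetrising reduction of a prochiral 2,2-disubstituted cyclopentane-1,3-dione distinguishes the enantiotopic carbonyls and their faces, so one hydride transfer sets both the quaternary centre (later C5a) and the carbinol (later C9a), with the hydroxyl cis to the small methyl group as is usual for 2-alkyl-2-(long-chain) diones.

Step 4
Reactants: 5 (2R,3S)-3-hydroxy-2-methyl-2-(4-methylpent-3-en-1-yl)cyclopentan-1-one
Product: 6 (2R,3S)-2-{2-[(2S)-3,3-dimethyloxiran-2-yl]ethyl}-3-hydroxy-2-methylcyclopentan-1-one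
Conditions: L-fructose-derived Shi ketone (cat.), KHSO5 (as 2KHSO5·KHSO4·K2SO4), K2CO3, Bu4NHSO4, MeCN/CH2(OMe)2/aq. borate buffer pH 10.5, 0 °C
Reagents that add atoms: potassium peroxymonosulfate, [K+].[O-]S(=O)(=O)OO
Why: Shi epoxidation of the trisubstituted olefin is reagent-controlled, the L-fructose-derived ketone giving the (S)-epoxide (the D-fructose-derived ketone gives the R series), and the ketone and free hydroxyl are tolerated at this pH.

Step 5
Reactants: 6 (2R,3S)-2-{2-[(2S)-3,3-dimethyloxiran-2-yl]ethyl}-3-hydroxy-2-methylcyclopentan-1-one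
Product: 7 (3S,5aR,8aS)-3-hydroxy-2,2,5a-trimethyloctahydrocyclopenta[b]oxepin-6-one (trans-fused)
Conditions: camphorsulfonic acid (cat.), CH2Cl2, −20 → 0 °C
Reagents that add atoms: none
Why: Acid-catalysed intramolecular epoxide opening by the ring hydroxyl at the tertiary epoxide carbon (7-endo, favoured electronically and by the strain of the alternative trans-fused six-membered ether on a cyclopentane) should close the oxepane, with C3 untouched and the trans ring fusion fixed by the existing centres.

Step 6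
Reactants: 7 (3S,5aR,8aS)-3-hydroxy-2,2,5a-trimethyloctahydrocyclopenta[b]oxepin-6-one
Product: 8 (3S,5aR,6S,8aS)-6-ethynyl-2,2,5a-trimethyloctahydro-2H-cyclopenta[b]oxepine-3,6-diol
Conditions: HC≡CMgBr, CeCl3, THF, −78 → 0 °C
Reagents that add atoms: ethynylmagnesium bromide, C#C[Mg]Br
Why: 1,2-Addition of the acetylide (organocerium to suppress enolisation) to the hindered cyclopentanone should occur anti to the angular methyl, as in the ethynylation of 17-keto steroids; the new carbinol centre is erased in step 7.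

Step 7
Reactants: 8 (3S,5aR,6S,8aS)-6-ethynyl-2,2,5a-trimethyloctahydro-2H-cyclopenta[b]oxepine-3,6-diol
Product: 9 (3S,5aS,9aS)-3-hydroxy-2,2,5a-trimethyl-6-methylideneoctahydro-1-benzoxepin-7(2H)-one
Conditions: [(4-CF3C6H4)3P]AuCl (cat.), AgSbF6 (cat.), 4 Å molecular sieves, CH2Cl2, rt → 40 °C
Reagents that add atoms: none
Why: Proposed new method: cationic monovalent gold activates the alkyne of 8, the C5a–C6 bond anti to gold migrates from the carbinol carbon to the internal alkyne carbon while the hydroxyl becomes the carbonyl, and protodeauration of the vinylgold releases the exocyclic methylene; the closest known reaction type is the gold-catalysed semipinacol ring expansion of 1-alkynylcyclobutanols to 2-alkylidenecyclopentanones, here extended from a four- to a five-membered carbinol. The six-membered ring is not closed by a cyclisation but grown from the five-membered one by this 1,2-alkyl shift, so no ring-closure mode applies. No stereocentre is created; C5a migrates with retention, and C3 and the ring-fusion CH–O (C8a, now C9a) are carried over unchanged. The step needs migration of the quaternary C5a in preference to the C7 methylene, which its higher substitution should secure, the driving force being the new carbonyl group and the cyclopentane-to-cyclohexanone change. It also needs the shift to outrun Meyer–Schuster isomerisation and alkyne hydration, for which water is excluded and a non-nucleophilic counter-ion is used; the hindered C3 hydroxyl is remote from the alkyne and should not interfere.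

Step 8
Reactants: 9 (3S,5aS,9aS)-3-hydroxy-2,2,5a-trimethyl-6-methylideneoctahydro-1-benzoxepin-7(2H)-one
Product: 11 (3S,5aS,6S,9aS)-3-hydroxy-2,2,5a-trimethyl-6-(prop-2-yn-1-yl)octahydro-1-benzoxepin-7(2H)-one, via silylalkynyl ketone 10 (not isolated)
Conditions: Me3SiC≡CH, n-BuLi, then Et2AlCl, hexane/Et2O, 0 °C; add 9, 0 °C → rt; then K2CO3, MeOH, rt
Reagents that add atoms: (trimethylsilyl)acetylene, C#C[Si](C)(C)C
Why: Conjugate alkynylation of the rigidly s-cis α-methylene ketone with a diethyl(alkynyl)alane is the classical 1,4-alkynyl transfer (the free hydroxyl only consumes reagent), and K2CO3 in MeOH then removes the C-silyl group and equilibrates C6 to the equatorial epimer cis to the angular methyl.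

Step 9
Reactants: 11 (3S,5aS,6S,9aS)-3-hydroxy-2,2,5a-trimethyl-6-(prop-2-yn-1-yl)octahydro-1-benzoxepin-7(2H)-one
Product: 12 (3S,5aS,6S,7R,9aS)-2,2,5a,7-tetramethyl-6-(prop-2-yn-1-yl)decahydro-1-benzoxepine-3,7-diol
Conditions: MeLi (excess), CeCl3, THF, −78 °C
Reagents that add atoms: methyllithium, [Li]C
Why: Organocerium methyl addition to the cyclohexanone should proceed by equatorial attack because the axial trajectory is blocked by the syn-axial angular methyl at C5a, which places the methyl equatorial and the hydroxyl axial (7R).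

Step 10
Reactants: 12 (3S,5aS,6S,7R,9aS)-2,2,5a,7-tetramethyl-6-(prop-2-yn-1-yl)decahydro-1-benzoxepine-3,7-diol
Product: 13 3,7-bis(trimethylsilyl) ether of 12
Conditions: N-(trimethylsilyl)imidazole, CH2Cl2, rt → 40 °C
Reagents that add atoms: N-(trimethylsilyl)imidazole, C[Si](C)(C)n1ccnc1
Why: Silylation with this strong silyl donor covers the secondary and the hindered tertiary hydroxyl without touching the terminal alkyne, removing the acidic protons for step 12 and masking the tertiary oxygen against attack on the activated alkyne in step 13.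

Step 11
Reactants: 7 (3S,5aR,8aS)-3-hydroxy-2,2,5a-trimethyloctahydrocyclopenta[b]oxepin-6-one
Product: 14 (3S,5aR,8aS)-3-[(tert-butyldimethylsilyl)oxy]-2,2,5a-trimethyloctahydrocyclopenta[b]oxepin-6-one
Conditions: TBSOTf, 2,6-lutidine, CH2Cl2, −78 °C
Reagents that add atoms: tert-butyldimethylsilyl trifluoromethanesulfonate, CC(C)(C)[Si](C)(C)OS(=O)(=O)C(F)(F)F
Why: Silyl triflate silylation of the hindered secondary alcohol at low temperature leaves the ketone untouched and gives the ether that keeps the left C3 oxygen free of acetate until the end.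

Step 12
Reactants: 13 3,7-bis(trimethylsilyl) ether of 12; 14 (3S,5aR,8aS)-3-[(tert-butyldimethylsilyl)oxy]-2,2,5a-trimethyloctahydrocyclopenta[b]oxepin-6-one
Product: 16 tertiary propargylic alcohol: 14 carrying at C6 a hydroxyl (cis to the angular methyl, 6S) and the alkynyl group C≡C–CH2–(C6 of the right half of 13), via lithium acetylide 15 (not isolated)
Conditions: n-BuLi, THF, −78 °C; then 14, −78 → −20 °C
Reagents that add atoms: none
Why: Addition of the lithium acetylide to the hindered cyclopentanone, again anti to the angular methyl, is the fragment union and installs the second 1-alkynylcyclopentanol; the configuration of the new carbinol is inconsequential.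

Step 13
Reactants: 16 tertiary propargylic alcohol
Product: 17 (E)-alkylidene ketone: left (3S,5aS,9aS)-3-(TBS-oxy)-2,2,5a-trimethyloctahydro-1-benzoxepin-7(2H)-one with C6′=CH–CH2–(C6 of the bis-silylated right half)
Conditions: [(4-CF3C6H4)3P]AuCl (cat.), AgSbF6 (cat.), 4 Å molecular sieves, CH2Cl2, rt → 40 °C
Reagents that add atoms: none
Why: Proposed new method: as in step 7, cationic monovalent gold activates the internal alkyne and the quaternary C5a′ shifts from the carbinol carbon to the proximal alkyne carbon anti to gold, protodeauration then giving the (E)-alkylidene ketone; the closest known reaction type is the gold-catalysed ring expansion of 1-alkynylcyclobutanols to (E)-2-alkylidenecyclopentanones, and the silylated tertiary oxygen and the absence of any olefin in 16 remove the usual competing nucleophiles.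

Step 14
Reactants: 17 (E)-alkylidene ketone
Product: 18 saturated ketone: left (3S,5aS,6S,9aS)-7-ketone linked C6′–CH2–CH2–C6 to the bis-silylated right half
Conditions: H2 (1 atm), Pd/C, EtOAc, rt
Reagents that add atoms: none
Why: Heterogeneous hydrogenation should saturate the conjugated exocyclic olefin from the face opposite the axial angular methyl, giving the equatorial side chain, which is also the thermodynamic epimer α to the ketone.

Step 15
Reactants: 18 saturated ketone
Product: 19 7′-methylidene compound (left half 3S,5aS,6R,9aS; silyl ethers retained)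
Conditions: Ph3PCH3Br, KOt-Bu, toluene, 90 °C
Reagents that add atoms: methyltriphenylphosphonium bromide, C[P+](c1ccccc1)(c1ccccc1)c1ccccc1.[Br-]
Why: Wittig methylenation under forcing conditions converts the hindered ketone into the exocyclic methylene, and the basic ylide cannot erode C6′ because it is already the thermodynamic epimer.

Step 16
Reactants: 19 7′-methylidene compound
Product: 20 right-half 3,7-diol with the left 3′-TBS ether retained
Conditions: PPTS (cat.), MeOH, 0 °C → rt
Reagents that add atoms: none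
Why: Mild acidic methanolysis removes both trimethylsilyl ethers while the far more stable, hindered TBS ether and the exocyclic olefin should survive.

Step 17
Reactants: 20 right-half 3,7-diol
Product: 21 right-half 3,7-diacetate with the left 3′-TBS ether
Conditions: Ac2O, DMAP, Et3N, toluene, 60 °C
Reagents that add atoms: acetic anhydride, CC(=O)OC(C)=O
Why: DMAP-catalysed acylation with excess anhydride at elevated temperature esterifies the secondary and the hindered axial tertiary hydroxyl, while the left C3′ oxygen is blocked as its silyl ether.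

Step 18
Reactants: 21 right-half 3,7-diacetate with the left 3′-TBS ether
Product: 22 (3S,5aS,6S,7R,9aS)-6-{2-[(3S,5aS,6R,9aS)-3-hydroxy-2,2,5a-trimethyl-7-methylidenedecahydro-1-benzoxepin-6-yl]ethyl}-2,2,5a,7-tetramethyldecahydro-1-benzoxepine-3,7-diyl diacetate
Conditions: HF·pyridine, pyridine/THF, 0 °C → rt
Reagents that add atoms: none
Why: Buffered fluoride cleavage of the silicon–oxygen bond frees the left C3′ hydroxyl without acyl migration or loss of the tertiary acetate.

**Compound list**

1 | 2-methylcyclopentane-1,3-dione | CC1C(=O)CCC1=O | starting material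
2 | acrolein | C=CC=O | starting material
3 | 3-(1-methyl-2,5-dioxocyclopentyl)propanal | CC1(CCC=O)C(=O)CCC1=O | intermediate
4 | 2-methyl-2-(4-methylpent-3-en-1-yl)cyclopentane-1,3-dione | CC(C)=CCCC1(C)C(=O)CCC1=O | intermediate
5 | (2R,3S)-3-hydroxy-2-methyl-2-(4-methylpent-3-en-1-yl)cyclopentan-1-one | O=C1[C@](C)(CCC=C(C)C)[C@@H](O)CC1 | intermediate
6 | (2R,3S)-2-{2-[(2S)-3,3-dimethyloxiran-2-yl]ethyl}-3-hydroxy-2-methylcyclopentan-1-one | O=C1[C@](C)(CC[C@@H]2OC2(C)C)[C@@H](O)CC1 | intermediate
7 | (3S,5aR,8aS)-3-hydroxy-2,2,5a-trimethyloctahydrocyclopenta[b]oxepin-6-one, trans-fused | O=C1[C@]2(C)CC[C@H](O)C(C)(C)O[C@H]2CC1 | intermediate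
8 | (3S,5aR,6S,8aS)-6-ethynyl-2,2,5a-trimethyloctahydro-2H-cyclopenta[b]oxepine-3,6-diol | C#C[C@]1(O)[C@]2(C)CC[C@H](O)C(C)(C)O[C@H]2CC1 | intermediate
9 | (3S,5aS,9aS)-3-hydroxy-2,2,5a-trimethyl-6-methylideneoctahydro-1-benzoxepin-7(2H)-one | C=C1[C@]2(C)CC[C@H](O)C(C)(C)O[C@H]2CCC1=O | intermediate
10 | (3S,5aS,6S,9aS)-3-hydroxy-2,2,5a-trimethyl-6-[3-(trimethylsilyl)prop-2-yn-1-yl]octahydro-1-benzoxepin-7(2H)-one | C[Si](C)(C)C#CC[C@H]1[C@]2(C)CC[C@H](O)C(C)(C)O[C@H]2CCC1=O | intermediate (not isolated)
11 | (3S,5aS,6S,9aS)-3-hydroxy-2,2,5a-trimethyl-6-(prop-2-yn-1-yl)octahydro-1-benzoxepin-7(2H)-one | C#CC[C@H]1[C@]2(C)CC[C@H](O)C(C)(C)O[C@H]2CCC1=O | intermediate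
12 | (3S,5aS,6S,7R,9aS)-2,2,5a,7-tetramethyl-6-(prop-2-yn-1-yl)decahydro-1-benzoxepine-3,7-diol | C#CC[C@H]1[C@]2(C)CC[C@H](O)C(C)(C)O[C@H]2CC[C@@]1(C)O | intermediate
13 | (3S,5aS,6S,7R,9aS)-2,2,5a,7-tetramethyl-6-(prop-2-yn-1-yl)-3,7-bis[(trimethylsilyl)oxy]decahydro-1-benzoxepine | C#CC[C@H]1[C@]2(C)CC[C@H](O[Si](C)(C)C)C(C)(C)O[C@H]2CC[C@@]1(C)O[Si](C)(C)C | intermediate
14 | (3S,5aR,8aS)-3-[(tert-butyldimethylsilyl)oxy]-2,2,5a-trimethyloctahydrocyclopenta[b]oxepin-6-one | O=C1[C@]2(C)CC[C@H](O[Si](C)(C)C(C)(C)C)C(C)(C)O[C@H]2CC1 | intermediate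
15 | lithium acetylide of 13 | [Li]C#CC[C@H]1[C@]2(C)CC[C@H](O[Si](C)(C)C)C(C)(C)O[C@H]2CC[C@@]1(C)O[Si](C)(C)C | intermediate (not isolated)
16 | (3S,5aR,6S,8aS)-3-[(tert-butyldimethylsilyl)oxy]-2,2,5a-trimethyl-6-{3-[(3S,5aS,6S,7R,9aS)-2,2,5a,7-tetramethyl-3,7-bis(trimethylsilyloxy)decahydro-1-benzoxepin-6-yl]prop-1-yn-1-yl}octahydro-2H-cyclopenta[b]oxepin-6-ol | O[C@@]1(C#CC[C@H]2[C@]3(C)CC[C@H](O[Si](C)(C)C)C(C)(C)O[C@H]3CC[C@@]2(C)O[Si](C)(C)C)[C@]4(C)CC[C@H](O[Si](C)(C)C(C)(C)C)C(C)(C)O[C@H]4CC1 | intermediate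
17 | (3S,5aS,6E,9aS)-3-[(tert-butyldimethylsilyl)oxy]-2,2,5a-trimethyl-6-{2-[(3S,5aS,6S,7R,9aS)-2,2,5a,7-tetramethyl-3,7-bis(trimethylsilyloxy)decahydro-1-benzoxepin-6-yl]ethylidene}octahydro-1-benzoxepin-7(2H)-one | O=C1CC[C@@H]2OC(C)(C)[C@@H](O[Si](C)(C)C(C)(C)C)CC[C@@]2(C)/C1=C\C[C@H]3[C@]4(C)CC[C@H](O[Si](C)(C)C)C(C)(C)O[C@H]4CC[C@@]3(C)O[Si](C)(C)C | intermediate
18 | (3S,5aS,6S,9aS)-3-[(tert-butyldimethylsilyl)oxy]-2,2,5a-trimethyl-6-{2-[(3S,5aS,6S,7R,9aS)-2,2,5a,7-tetramethyl-3,7-bis(trimethylsilyloxy)decahydro-1-benzoxepin-6-yl]ethyl}octahydro-1-benzoxepin-7(2H)-one | O=C1CC[C@@H]2OC(C)(C)[C@@H](O[Si](C)(C)C(C)(C)C)CC[C@@]2(C)[C@@H]1CC[C@H]3[C@]4(C)CC[C@H](O[Si](C)(C)C)C(C)(C)O[C@H]4CC[C@@]3(C)O[Si](C)(C)C | intermediate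
19 | 7′-methylidene analogue of 18 (left half 3S,5aS,6R,9aS; right half unchanged) | C=C1CC[C@@H]2OC(C)(C)[C@@H](O[Si](C)(C)C(C)(C)C)CC[C@@]2(C)[C@@H]1CC[C@H]3[C@]4(C)CC[C@H](O[Si](C)(C)C)C(C)(C)O[C@H]4CC[C@@]3(C)O[Si](C)(C)C | intermediate
20 | (3S,5aS,6S,7R,9aS)-6-{2-[(3S,5aS,6R,9aS)-3-[(tert-butyldimethylsilyl)oxy]-2,2,5a-trimethyl-7-methylidenedecahydro-1-benzoxepin-6-yl]ethyl}-2,2,5a,7-tetramethyldecahydro-1-benzoxepine-3,7-diol | C=C1CC[C@@H]2OC(C)(C)[C@@H](O[Si](C)(C)C(C)(C)C)CC[C@@]2(C)[C@@H]1CC[C@H]3[C@]4(C)CC[C@H](O)C(C)(C)O[C@H]4CC[C@@]3(C)O | intermediate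
21 | 3,7-diacetate of 20 | C=C1CC[C@@H]2OC(C)(C)[C@@H](O[Si](C)(C)C(C)(C)C)CC[C@@]2(C)[C@@H]1CC[C@H]3[C@]4(C)CC[C@H](OC(C)=O)C(C)(C)O[C@H]4CC[C@@]3(C)OC(C)=O | intermediate
22 | (3S,5aS,6S,7R,9aS)-6-{2-[(3S,5aS,6R,9aS)-3-hydroxy-2,2,5a-trimethyl-7-methylidenedecahydro-1-benzoxepin-6-yl]ethyl}-2,2,5a,7-tetramethyldecahydro-1-benzoxepine-3,7-diyl diacetate | C=C1CC[C@@H]2OC(C)(C)[C@@H](O)CC[C@@]2(C)[C@@H]1CC[C@H]1[C@]2(C)CC[C@H](OC(C)=O)C(C)(C)O[C@H]2CC[C@@]1(C)OC(C)=O | target

**Totals and risks**

Total step count: 18. Longest linear sequence: 17 (steps 1–10, then 12–18; step 11 is a one-step branch from 7).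

Steps most likely to fail:

1. Step 7 (proposed new method). The 1,2-shift of a five-membered carbinol may be too slow, so that gold-mediated hydration or Meyer–Schuster isomerisation of the propargylic alcohol takes over. The fallback uses the known Lewis-acid semipinacol ring expansion of α-hydroxy epoxides and sets out from 8. Semi-hydrogenation over Pd/CaCO3 poisoned with Pb(OAc)2 and quinoline would give the vinyl carbinol F1. Hydroxyl-directed epoxidation with VO(acac)2 and t-BuOOH would give the epoxy alcohol F2. ZnBr2 or BF3·OEt2 in CH2Cl2 should then induce migration of the quaternary C5a to the oxirane carbon and give the 6-(hydroxymethyl) ketone F3. Selective mesylation of the primary hydroxyl (MsCl, Et3N, −20 °C) would give the mesylate F4, and elimination with DBU comes back to the route at 9.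

2. Step 13 (proposed new method). The shift may again be slow on the larger substrate, allowing capture of the activated alkyne by a silyl ether oxygen or by adventitious water. The fallback sets out from 16 and uses the same known epoxide semipinacol chemistry. trans-Hydroalumination with NaAlH2(OCH2CH2OMe)2 in THF would give the (E)-allylic alcohol F5, and VO(acac)2 with t-BuOOH the epoxy alcohol F6. ZnBr2 should then give the ring-expanded β-hydroxy ketone F7. Mesylation to the mesylate F8 and DBU elimination would give 17, possibly accompanied by its (Z)-isomer F9; both converge under the hydrogenation conditions of step 14, and the route is rejoined at 18.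

3. Step 5. The epoxide opening may lack regio- or chemoselectivity, through 6-exo attack at the secondary epoxide carbon or capture of the epoxide by the ketone oxygen to give a bicyclic ketal. The fallback replaces epoxide opening by haloetherification of an olefin and sets out from 6. Cp2TiCl (from Cp2TiCl2 and Mn) would isomerise the epoxide to the exo-methylene allylic alcohol F10 with C3 intact. N-Iodosuccinimide in CH2Cl2 should then close the oxepane in the Markovnikov 7-exo sense, the ring hydroxyl attacking the tertiary olefin carbon, to give the iodomethyl oxepane F11. Bu3SnH with AIBN would reduce the C–I bond to the second methyl group and come back to the route at 7.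

**Further compounds**

F1 | step 7 | (3S,5aR,6S,8aS)-6-ethenyl-2,2,5a-trimethyloctahydro-2H-cyclopenta[b]oxepine-3,6-diol | C=C[C@]1(O)[C@]2(C)CC[C@H](O)C(C)(C)O[C@H]2CC1
F2 | step 7 | 2,2,5a-trimethyl-6-(oxiran-2-yl)octahydro-2H-cyclopenta[b]oxepine-3,6-diol (ring centres as in F1, mixture at the oxirane carbon) | O[C@@]1(C2CO2)[C@]3(C)CC[C@H](O)C(C)(C)O[C@H]3CC1
F3 | step 7 | (3S,5aS,9aS)-3-hydroxy-6-(hydroxymethyl)-2,2,5a-trimethyloctahydro-1-benzoxepin-7(2H)-one (C6 unassigned) | OCC1[C@]2(C)CC[C@H](O)C(C)(C)O[C@H]2CCC1=O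
F4 | step 7 | primary methanesulfonate of F3 | CS(=O)(=O)OCC1[C@]2(C)CC[C@H](O)C(C)(C)O[C@H]2CCC1=O
F5 | step 13 | (E)-allylic alcohol from trans-reduction of the alkyne of 16 | O[C@@]1(/C=C/C[C@H]2[C@]3(C)CC[C@H](O[Si](C)(C)C)C(C)(C)O[C@H]3CC[C@@]2(C)O[Si](C)(C)C)[C@]4(C)CC[C@H](O[Si](C)(C)C(C)(C)C)C(C)(C)O[C@H]4CC1
F6 | step 13 | trans-epoxy alcohol from F5 (mixture at the oxirane carbons) | O[C@@]1(C5OC5C[C@H]2[C@]3(C)CC[C@H](O[Si](C)(C)C)C(C)(C)O[C@H]3CC[C@@]2(C)O[Si](C)(C)C)[C@]4(C)CC[C@H](O[Si](C)(C)C(C)(C)C)C(C)(C)O[C@H]4CC1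
F7 | step 13 | ring-expanded β-hydroxy ketone: 18 with a hydroxyl on the linker carbon next to C6′ (C6′ and carbinol unassigned) | O=C1CC[C@@H]2OC(C)(C)[C@@H](O[Si](C)(C)C(C)(C)C)CC[C@@]2(C)C1C(O)C[C@H]3[C@]4(C)CC[C@H](O[Si](C)(C)C)C(C)(C)O[C@H]4CC[C@@]3(C)O[Si](C)(C)C
F8 | step 13 | methanesulfonate of F7 | O=C1CC[C@@H]2OC(C)(C)[C@@H](O[Si](C)(C)C(C)(C)C)CC[C@@]2(C)C1C(OS(C)(=O)=O)C[C@H]3[C@]4(C)CC[C@H](O[Si](C)(C)C)C(C)(C)O[C@H]4CC[C@@]3(C)O[Si](C)(C)C
F9 | step 13 | (Z)-isomer of 17 | O=C1CC[C@@H]2OC(C)(C)[C@@H](O[Si](C)(C)C(C)(C)C)CC[C@@]2(C)/C1=C/C[C@H]3[C@]4(C)CC[C@H](O[Si](C)(C)C)C(C)(C)O[C@H]4CC[C@@]3(C)O[Si](C)(C)C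
F10 | step 5 | (2R,3S)-3-hydroxy-2-[(3S)-3-hydroxy-4-methylpent-4-en-1-yl]-2-methylcyclopentan-1-one | O=C1[C@](C)(CC[C@H](O)C(C)=C)[C@@H](O)CC1
F11 | step 5 | (3S,5aR,8aS)-3-hydroxy-2-(iodomethyl)-2,5a-dimethyloctahydrocyclopenta[b]oxepin-6-one (mixture at C2) | O=C1[C@]2(C)CC[C@H](O)C(C)(CI)O[C@H]2CC1
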